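A direct plan would build both rings from protected phloroglucinol units and join them late by a copper-catalysed Ullmann etherification of phenol A1 [2,6-bis(benzyloxy)-4-(methoxymethoxy)phenol] with bromide A2 [1-(benzyloxy)-3-bromo-5-(methoxymethoxy)benzene] to give diaryl ether A3; acetal cleavage, sulfation and hydrogenolysis would finish it.
Its weakest steps would be:
(a) the aryl–oxygen coupling to A3, because a phenol flanked by two benzyloxy groups would have to attack an electron-rich aryl bromide, on material that would by then be six to eight steps deep;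
(b) the construction of phloroglucinol A4 by condensation of acyclic esters and decarboxylation, because two steps would only deliver a compound that can be bought;
(c) the one-pot deacetylation/benzylation of triacetate A5 and the mono-protection of hydroquinone A6, because both desymmetrisations would rest on dosing and small rate differences, not on structure.

**Plan of the new route**
The retrosynthesis removes the sulfates and pivalates, cuts ring B itself at C1–C2 by a retro-Claisen ring transformation to a 2-pyranone, then cuts the O–CH2 bond by a retro-Williamson step to 3,5-dimethoxyphenol.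
Enabling feature: in ring B the carbon bearing the ether oxygen (C1) lies between two hydroxylated carbons (C2, C6) with the third oxygen para (C4). Ring B is thus a 2-aryloxyphloroglucinol, the aromatic tautomer of a cyclised 6-aryloxy-3,5-dioxohexanoate, whose masked form is a 6-(aryloxymethyl)-4-methoxy-2-pyranone.
Ring A is bought; ring B arises last, from the five ring carbons and the exocyclic CH2 of the pyranone. The congested aryl–oxygen bond is therefore made as an SN2 etherification at an sp3 carbon that only later becomes aromatic.
The ring construction itself differentiates the oxygens of ring B: two free phenols that stay free, and a methyl ether at the future sulfate position. No hindered Ullmann coupling, no synthesis of a commercial phenol and no rate-controlled mono-protection occurs.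

Key step: step 3

Assumption: the target is taken as drawn, the bis(hydrogen sulfate); the sulfated compounds would be handled as salts and the free acid liberated only in the last operation, cold, by cation exchange. Compounds 1 and 3 are articles of commerce.

**Step 1**
Reactants: 1 4-methoxy-6-methyl-2H-pyran-2-one
Product: 2 6-(bromomethyl)-4-methoxy-2H-pyran-2-one
Conditions: NBS (1.05 equiv), AIBN (5 mol %), PhCF3, reflux
Reagents that add atoms: N-bromosuccinimide, O=C1CCC(=O)N1Br
Why: Wohl–Ziegler bromination – the radical chain abstracts hydrogen from the 6-methyl group, whose radical is conjugated with the pyranone diene, and non-polar radical conditions suppress ionic bromination at C3; no stereocentre is formed.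

**Step 2**
Reactants: 2 6-(bromomethyl)-4-methoxy-2H-pyran-2-one; 3 3,5-dimethoxyphenol
Product: 4 6-[(3,5-dimethoxyphenoxy)methyl]-4-methoxy-2H-pyran-2-one
Conditions: K2CO3 (1.5 equiv), acetone, rt → 50 °C
Reagents that add atoms: none
Why: Williamson ether synthesis – the phenoxide of 3 displaces the primary, allylic-type bromide by SN2, so the future hindered aryl–oxygen bond of ring B is made at an unhindered sp3 carbon, and a carbonate base in a dipolar aprotic solvent favours O- over C-alkylation.

**Step 3**
Reactants: 4 6-[(3,5-dimethoxyphenoxy)methyl]-4-methoxy-2H-pyran-2-one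
Product: 7 2-(3,5-dimethoxyphenoxy)-5-methoxybenzene-1,3-diol, via ring-opened keto ester 5 (not isolated), via cyclic enedione 6 (not isolated)
Conditions: NaOMe (5 equiv), dry MeOH, sealed vessel, 130 °C, Ar; then 1 M HCl to pH 4
Reagents that add atoms: none
Why: Proposed new method: methoxide should add to the lactone carbonyl of 4 and open it to the enolate of keto ester 5, in which the ester and the aryloxyacetonyl chain are cis on the enol ether double bond as a legacy of the ring; reversible deprotonation at the ArO–CH2–C(=O) carbon then allows an intramolecular Claisen condensation on the ester carbonyl, a 6-(enolexo)-exo-trig closure that forms the C1–C2 bond of ring B and gives enedione 6 after loss of methoxide, and enolisation of 6 to the resorcinol dianion is irreversible and draws the earlier equilibria forward. The closest known reaction type is the NaOMe-induced conversion of 4-methoxy-6-methyl-2-pyranone into 5-methoxyresorcinol (and, for the closure itself, the base-mediated cyclisation of 5-oxo esters to cyclohexane-1,3-diones); what is new is that the carbanion carbon carries an aryloxy group, which should raise its acidity and ease the closure while turning an ether CH2 into the fully substituted aromatic carbon of a diaryl ether. No stereocentre survives, since the CH(OAr) centre of 6 is lost on aromatisation. The step needs C-acylation at the aryloxymethyl carbon in preference to retro-Claisen cleavage at the ketone, reclosure to the pyranone and displacement of the aryloxy group; the substrate should secure this because only the six-membered C-acylation leads to an aromatic, irreversibly deprotonated product, the aryloxy group sits on an sp3 carbon where addition–elimination is impossible, and methoxide matched to the methyl enol ether makes alkoxide exchange at C4 degenerate.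

**Step 4**
Reactants: 7 2-(3,5-dimethoxyphenoxy)-5-methoxybenzene-1,3-diol
Product: 8 2-(3-hydroxy-5-methoxyphenoxy)-5-methoxybenzene-1,3-diol
Conditions: NaSEt (5 equiv), DMF, 130 °C, Ar; then 1 M HCl
Reagents that add atoms: none
Why: Nucleophilic (SN2) O-demethylation by thiolate – ring B is present as its bis-phenoxide and is thereby shielded, the two methoxy groups of ring A are symmetry-equivalent so only one product can arise, and the phenoxide formed by the first cleavage shuts down the second, which is the known basis of mono-demethylation of 3,5-dimethoxyarenes.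

**Step 5**
Reactants: 8 2-(3-hydroxy-5-methoxyphenoxy)-5-methoxybenzene-1,3-diol
Product: 9 3-{4-methoxy-2,6-bis[(2,2-dimethylpropanoyl)oxy]phenoxy}-5-methoxyphenyl 2,2-dimethylpropanoate
Conditions: PivCl (4.5 equiv), Et3N (6 equiv), DMAP (0.2 equiv), CH2Cl2, 0 °C → rt
Reagents that add atoms: pivaloyl chloride, CC(C)(C)C(=O)Cl
Why: Exhaustive O-acylation (nucleophilic acyl substitution under DMAP catalysis) masks exactly the three hydroxyls that stay free in the target, using hindered esters chosen to tolerate BBr3 and to leave under mild base.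

**Step 6**
Reactants: 9 3-{4-methoxy-2,6-bis[(2,2-dimethylpropanoyl)oxy]phenoxy}-5-methoxyphenyl 2,2-dimethylpropanoate
Product: 10 3-{4-hydroxy-2,6-bis[(2,2-dimethylpropanoyl)oxy]phenoxy}-5-hydroxyphenyl 2,2-dimethylpropanoate
Conditions: BBr3 (6 equiv), CH2Cl2, −78 → 0 °C; MeOH then H2O quench at 0 °C
Reagents that add atoms: none
Why: Lewis acid ether cleavage – BBr3 coordinates the two methoxy oxygens and bromide removes the methyl groups by SN2, while the aryl pivalates (no alkyl–oxygen bond to cleave, carbonyl sterically shielded) and the diaryl ether should persist at low temperature.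

**Step 7**
Reactants: 10 3-{4-hydroxy-2,6-bis[(2,2-dimethylpropanoyl)oxy]phenoxy}-5-hydroxyphenyl 2,2-dimethylpropanoate
Product: 11 3-{2,6-bis[(2,2-dimethylpropanoyl)oxy]-4-(sulfooxy)phenoxy}-5-(sulfooxy)phenyl 2,2-dimethylpropanoate
Conditions: SO3·pyridine (6 equiv), pyridine, 40 °C; concentrate, C18 chromatography (bis-pyridinium salt)
Reagents that add atoms: sulfur trioxide–pyridine complex, O=S(=O)([O-])[n+]1ccccc1
Why: O-Sulfonation of the two free, unhindered phenols; the three acylated oxygens cannot react, so the sulfation pattern is fixed by the way ring B was built and ring A was demethylated.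

**Step 8**
Reactants: 11 3-{2,6-bis[(2,2-dimethylpropanoyl)oxy]-4-(sulfooxy)phenoxy}-5-(sulfooxy)phenyl 2,2-dimethylpropanoate
Product: 12 3-[2,6-dihydroxy-4-(sulfooxy)phenoxy]-5-hydroxyphenyl hydrogen sulfate (target)
Conditions: NaOMe (6 equiv), MeOH, 0 °C → rt, Ar; Dowex 50W (H+ form) to pH 7, C18 (disodium salt); Dowex 50W (H+ form), H2O, 0 °C, lyophilise (store as disodium salt)
Reagents that add atoms: none
Why: Base-mediated transesterification (methanolysis) of the three aryl pivalates, to which aryl sulfate monoester anions are inert, followed by cold cation exchange to the free bis(hydrogen sulfate); the target has no stereocentre.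

## Compound list

1 | 4-methoxy-6-methyl-2H-pyran-2-one | COC1=CC(=O)OC(C)=C1 | starting material
2 | 6-(bromomethyl)-4-methoxy-2H-pyran-2-one | COC1=CC(=O)OC(CBr)=C1 | intermediate
3 | 3,5-dimethoxyphenol | COc1cc(O)cc(OC)c1 | starting material
4 | 6-[(3,5-dimethoxyphenoxy)methyl]-4-methoxy-2H-pyran-2-one | COC1=CC(=O)OC(COc2cc(OC)cc(OC)c2)=C1 | intermediate
5 | methyl (2E)-6-(3,5-dimethoxyphenoxy)-3-methoxy-5-oxohex-2-enoate | COC(=O)/C=C(\CC(=O)COc1cc(OC)cc(OC)c1)OC | intermediate (not isolated)
6 | 2-(3,5-dimethoxyphenoxy)-5-methoxycyclohex-4-ene-1,3-dione (racemic, transient) | COC1=CC(=O)C(Oc2cc(OC)cc(OC)c2)C(=O)C1 | intermediate (not isolated)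
7 | 2-(3,5-dimethoxyphenoxy)-5-methoxybenzene-1,3-diol | COc1cc(OC)cc(Oc2c(O)cc(OC)cc2O)c1 | intermediate
8 | 2-(3-hydroxy-5-methoxyphenoxy)-5-methoxybenzene-1,3-diol | COc1cc(O)cc(Oc2c(O)cc(OC)cc2O)c1 | intermediate
9 | 3-{4-methoxy-2,6-bis[(2,2-dimethylpropanoyl)oxy]phenoxy}-5-methoxyphenyl 2,2-dimethylpropanoate | CC(C)(C)C(=O)Oc1cc(OC)cc(Oc2c(OC(=O)C(C)(C)C)cc(OC)cc2OC(=O)C(C)(C)C)c1 | intermediate
10 | 3-{4-hydroxy-2,6-bis[(2,2-dimethylpropanoyl)oxy]phenoxy}-5-hydroxyphenyl 2,2-dimethylpropanoate | CC(C)(C)C(=O)Oc1cc(O)cc(Oc2c(OC(=O)C(C)(C)C)cc(O)cc2OC(=O)C(C)(C)C)c1 | intermediate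
11 | 3-{2,6-bis[(2,2-dimethylpropanoyl)oxy]-4-(sulfooxy)phenoxy}-5-(sulfooxy)phenyl 2,2-dimethylpropanoate | CC(C)(C)C(=O)Oc1cc(OS(=O)(=O)O)cc(Oc2c(OC(=O)C(C)(C)C)cc(OS(=O)(=O)O)cc2OC(=O)C(C)(C)C)c1 | intermediate
12 | 3-[2,6-dihydroxy-4-(sulfooxy)phenoxy]-5-hydroxyphenyl hydrogen sulfate | O=S(=O)(O)Oc1cc(O)cc(Oc2c(O)cc(OS(=O)(=O)O)cc2O)c1 | target

Total step count: 8. Longest linear sequence: 8 steps (1 → 12); 3 enters at step 2.

**Steps most likely to fail**

Step 3 (key step). The ring-opened keto ester could fragment by retro-Claisen attack of methoxide at the ketone, or could simply reclose to the pyranone faster than the aryloxymethyl carbon is deprotonated and acylated. The fallback uses known chemistry, sets out from 1 and returns at 7. The parent ring transformation of 1 (NaOMe, MeOH, sealed vessel, heat) would give 5-methoxybenzene-1,3-diol F1, which can also be bought. MOMCl and iPr2NEt in CH2Cl2 would give 1-methoxy-3,5-bis(methoxymethoxy)benzene F2. Directed ortho-lithiation between the two acetal oxygens (n-BuLi, THF, 0 °C), then B(OMe)3 and H2O2, would give 4-methoxy-2,6-bis(methoxymethoxy)phenol F3. Ullmann etherification of F3 with commercial 1-bromo-3,5-dimethoxybenzene (CuI, picolinic acid, K3PO4, DMSO, 90 °C) would give 2-(3,5-dimethoxyphenoxy)-5-methoxy-1,3-bis(methoxymethoxy)benzene F4, and HCl in MeOH would release 7. This gives up the ring construction, but places the hindered coupling early, on a short fragment and a purchased bromide.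

Step 6. Pivaloyl groups could be lost or could migrate under the Lewis acid, or the ester-deactivated methyl ethers could cleave incompletely. The fallback sets out from 8 and returns at 12, replacing acyl masks by sulfonate masks that are inert to BBr3. TsCl, Et3N and DMAP would give 3-{4-methoxy-2,6-bis[(4-methylbenzenesulfonyl)oxy]phenoxy}-5-methoxyphenyl 4-methylbenzenesulfonate F5. BBr3 in CH2Cl2 would give 3-{4-hydroxy-2,6-bis[(4-methylbenzenesulfonyl)oxy]phenoxy}-5-hydroxyphenyl 4-methylbenzenesulfonate F6. SO3·pyridine would give 3-{2,6-bis[(4-methylbenzenesulfonyl)oxy]-4-(sulfooxy)phenoxy}-5-(sulfooxy)phenyl 4-methylbenzenesulfonate F7. KOH in aqueous MeOH at 60 °C under Ar, to which sulfate monoester anions are inert, followed by cold cation exchange, would give 12.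

Step 4. Chemoselectivity could be lost through a second demethylation on ring A or attack on the methyl ether of ring B. The fallback sets out from 2 and returns at 8, moving the desymmetrisation of ring A in front of the key step. Alkylation of commercial 5-methoxybenzene-1,3-diol (3 equiv, excess recovered by extraction) with 2 (K2CO3, acetone) would give 6-[(3-hydroxy-5-methoxyphenoxy)methyl]-4-methoxy-2H-pyran-2-one F8. The conditions of step 3 would then convert F8 directly into 8, at the price of one mono-alkylation of a symmetric diol on cheap first-step material.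

## Further compounds

F1 | step 3 | 5-methoxybenzene-1,3-diol | COc1cc(O)cc(O)c1
F2 | step 3 | 1-methoxy-3,5-bis(methoxymethoxy)benzene | COCOc1cc(OC)cc(OCOC)c1
F3 | step 3 | 4-methoxy-2,6-bis(methoxymethoxy)phenol | COCOc1cc(OC)cc(OCOC)c1O
F4 | step 3 | 2-(3,5-dimethoxyphenoxy)-5-methoxy-1,3-bis(methoxymethoxy)benzene | COCOc1cc(OC)cc(OCOC)c1Oc1cc(OC)cc(OC)c1
F5 | step 6 | 3-{4-methoxy-2,6-bis[(4-methylbenzenesulfonyl)oxy]phenoxy}-5-methoxyphenyl 4-methylbenzenesulfonate | Cc1ccc(cc1)S(=O)(=O)Oc1cc(OC)cc(Oc2c(OS(=O)(=O)c3ccc(C)cc3)cc(OC)cc2OS(=O)(=O)c2ccc(C)cc2)c1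
F6 | step 6 | 3-{4-hydroxy-2,6-bis[(4-methylbenzenesulfonyl)oxy]phenoxy}-5-hydroxyphenyl 4-methylbenzenesulfonate | Cc1ccc(cc1)S(=O)(=O)Oc1cc(O)cc(Oc2c(OS(=O)(=O)c3ccc(C)cc3)cc(O)cc2OS(=O)(=O)c2ccc(C)cc2)c1
F7 | step 6 | 3-{2,6-bis[(4-methylbenzenesulfonyl)oxy]-4-(sulfooxy)phenoxy}-5-(sulfooxy)phenyl 4-methylbenzenesulfonate | Cc1ccc(cc1)S(=O)(=O)Oc1cc(OS(=O)(=O)O)cc(Oc2c(OS(=O)(=O)c3ccc(C)cc3)cc(OS(=O)(=O)O)cc2OS(=O)(=O)c2ccc(C)cc2)c1
F8 | step 4 | 6-[(3-hydroxy-5-methoxyphenoxy)methyl]-4-methoxy-2H-pyran-2-one | COC1=CC(=O)OC(COc2cc(O)cc(OC)c2)=C1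
A1 | direct plan | 2,6-bis(benzyloxy)-4-(methoxymethoxy)phenol | COCOc1cc(OCc2ccccc2)c(O)c(OCc2ccccc2)c1
A2 | direct plan | 1-(benzyloxy)-3-bromo-5-(methoxymethoxy)benzene | COCOc1cc(Br)cc(OCc2ccccc2)c1
A3 | direct plan | 1,3-bis(benzyloxy)-2-[3-(benzyloxy)-5-(methoxymethoxy)phenoxy]-5-(methoxymethoxy)benzene | COCOc1cc(OCc2ccccc2)cc(Oc2c(OCc3ccccc3)cc(OCOC)cc2OCc2ccccc2)c1
A4 | direct plan | benzene-1,3,5-triol (phloroglucinol) | Oc1cc(O)cc(O)c1
A5 | direct plan | benzene-1,3,5-triyl triacetate | CC(=O)Oc1cc(OC(C)=O)cc(OC(C)=O)c1
A6 | direct plan | 2,6-bis(benzyloxy)benzene-1,4-diol | Oc1cc(OCc2ccccc2)c(O)c(OCc2ccccc2)c1
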